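**Retrosynthetic overview**
1. Target ⇒ Cα–O bond (key step, sets the only stereocentre): 2'-OH-directed asymmetric α-hydroxylation of the 4'-O-geranyl dihydrochalcone.
2. ⇒ ArO–geranyl bond: regioselective O-alkylation of 2',4',4-trihydroxydihydrochalcone with geranyl bromide.
3. ⇒ aryl–C(=O) bond: Friedel–Crafts acylation of resorcinol with 3-(4-hydroxyphenyl)propanoic acid.
4. No ring is formed in the route; both benzene rings come from the starting materials.

Assumption: the stereocentre in the given SMILES is (R) (OH > ArC=O > CH2Ar > H); BF3·OEt2 in step 1 is taken as reaction medium and Lewis acid that is not consumed by the reaction.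

**Step 1**
Reactants: 1 3-(4-hydroxyphenyl)propanoic acid (phloretic acid); 2 resorcinol (benzene-1,3-diol)
Product: 3 1-(2,4-dihydroxyphenyl)-3-(4-hydroxyphenyl)propan-1-one
Conditions: BF3·OEt2 (neat), 85 °C, 2 h; then aq. NaOAc
Reagents that add atoms: none
Why: Friedel–Crafts (Nencki-type) acylation, in which the BF3-activated acid attacks C4 of resorcinol (para to one OH, ortho to the other), a ring far more nucleophilic than the monophenol ring of 1, and the resulting o-hydroxy ketone is deactivated toward a second acylation.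

**Step 2**
Reactants: 3 1-(2,4-dihydroxyphenyl)-3-(4-hydroxyphenyl)propan-1-one; 4 geranyl bromide [(2E)-1-bromo-3,7-dimethylocta-2,6-diene] (1.05 equiv)
Product: 5 1-{4-[(2E)-3,7-dimethylocta-2,6-dien-1-yl]oxy-2-hydroxyphenyl}-3-(4-hydroxyphenyl)propan-1-one
Conditions: K2CO3 (1.1 equiv), acetone, reflux, 6 h
Reagents that add atoms: none
Why: Williamson ether synthesis (SN2 at the primary allylic bromide, E geometry kept), selective because the 4'-OH para to the ketone (pKa about 7.5–8) is the only phenol ionised by one equivalent of carbonate, while the chelated 2'-OH and the B-ring phenol (pKa about 10) stay largely protonated, as in the known 7-O-alkylations of naringenin.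

**Step 3**
Reactants: 5 1-{4-[(2E)-3,7-dimethylocta-2,6-dien-1-yl]oxy-2-hydroxyphenyl}-3-(4-hydroxyphenyl)propan-1-one
Product: 7 (2R)-1-{4-[(2E)-3,7-dimethylocta-2,6-dien-1-yl]oxy-2-hydroxyphenyl}-2-hydroxy-3-(4-hydroxyphenyl)propan-1-one (target), via titanium-chelated Z-enol 6 (not isolated)
Conditions: Ti(OiPr)4 (2.2 equiv), DIPT (2.6 equiv) as the single enantiomer selected for (R)-7, 4 Å MS, CH2Cl2, −20 °C; TBHP (1.5 equiv, in decane), −20 → 0 °C, 24–48 h; aq. tartaric acid/FeSO4 work-up
Reagents that add atoms: tert-butyl hydroperoxide (TBHP), CC(C)(C)OO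
Why: Proposed new method: a phenol-anchored Sharpless-type enol oxidation, in which the 2'-phenoxide exchanges onto the chiral Ti(IV)–tartrate, the chelated and thereby acidified aryl ketone enolises toward its only α-CH2 to the Ti-bound Z-enol 6, and the η2-bound tert-butyl peroxide on the same titanium assembly transfers its oxygen to one enantioface of Cα, so the new C–O bond and the (R) centre are set under tartrate control (the facial sense cannot be predicted from the allylic-alcohol mnemonic, so it is checked on the first run by chiral HPLC against material from the fallback), while the geranyl alkenes and the B-ring phenol, which have no enol next to a titanium anchor, are not oxidised; the closest known reaction type is the Ti(OiPr)4/tartrate/TBHP asymmetric α-hydroxylation of β-hydroxy ketones and of enolised cyclic 1,2-diones (hydroxyl-directed Sharpless oxidation of enols).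

**Compound list**
1 | 3-(4-hydroxyphenyl)propanoic acid (phloretic acid) | O=C(O)CCc1ccc(O)cc1 | starting material
2 | resorcinol | Oc1cccc(O)c1 | starting material
3 | 1-(2,4-dihydroxyphenyl)-3-(4-hydroxyphenyl)propan-1-one | O=C(CCc1ccc(O)cc1)c1ccc(O)cc1O | intermediate
4 | geranyl bromide, (2E)-1-bromo-3,7-dimethylocta-2,6-diene | CC(C)=CCC/C(C)=C/CBr | starting material
5 | 1-{4-[(2E)-3,7-dimethylocta-2,6-dien-1-yl]oxy-2-hydroxyphenyl}-3-(4-hydroxyphenyl)propan-1-one | CC(C)=CCC/C(C)=C/COc1ccc(C(=O)CCc2ccc(O)cc2)c(O)c1 | intermediate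
6 | titanium-chelated (Z)-enol of 5, (1Z)-1-{4-[(2E)-3,7-dimethylocta-2,6-dien-1-yl]oxy-2-hydroxyphenyl}-3-(4-hydroxyphenyl)prop-1-en-1-ol (SMILES drawn metal-free) | CC(C)=CCC/C(C)=C/COc1ccc(/C(O)=C/Cc2ccc(O)cc2)c(O)c1 | intermediate
7 | (2R)-1-{4-[(2E)-3,7-dimethylocta-2,6-dien-1-yl]oxy-2-hydroxyphenyl}-2-hydroxy-3-(4-hydroxyphenyl)propan-1-one | CC(C)=CCC/C(C)=C/COc1ccc(C(=O)[C@H](O)Cc2ccc(O)cc2)c(O)c1 | target

**Totals**
Total step count: 3. Longest linear sequence: 3 steps (1/2 → 3 → 5 → 7).

**Steps most likely to fail**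

Step 3 (the proposed new step, highest risk). Enolisation of the Ti-chelated ketone may be slow at low temperature. Facial control for an aryl enol anchored through a phenoxide is unproven. The product may be hydroxylated a second time, cleaved, or racemised through a titanium enediolate, so the reaction is stopped at partial conversion and 5 is recycled. The fallback uses known chemistry, sets out from 5 and comes back at 7. Both phenols of 5 are silylated (TBSCl, imidazole, DMAP, DMF) to give the bis-TBS ether of 5 F1. NaHMDS in THF at −78 °C converts it into the sodium Z-enolate F2. This is hydroxylated in the same flask with (−)-[(8,8-dichlorocamphoryl)sulfonyl]oxaziridine (Davis reagent-controlled enolate hydroxylation; this is the antipode of the reagent that gives (S)-acyloins from Z-enolates of aryl ethyl ketones) to give the (R)-α-hydroxy ketone bis-TBS ether F3. TBAF buffered with AcOH (THF, 0 °C) then frees both phenols without base-induced racemisation and gives 7.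

Step 2. The B-ring phenol may also be alkylated, and bis-ether or C-geranylated by-products may form. The fallback sets out from 4 and comes back at 5, and it makes the ether where only one non-chelated phenol is present. Compound 4 alkylates commercial 2,4-dihydroxyacetophenone (K2CO3, acetone) to give 1-{4-[(2E)-3,7-dimethylocta-2,6-dien-1-yl]oxy-2-hydroxyphenyl}ethan-1-one F4. Claisen–Schmidt condensation with commercial 4-hydroxybenzaldehyde (KOH, EtOH/H2O) gives the (E)-chalcone F5. Chemoselective hydrogenation of the enone C=C (H2 1 atm, RhCl(PPh3)3, PhH/EtOH), which leaves the trisubstituted geranyl alkenes and the allyl aryl ether alone, gives 5.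

Step 1. O-acylation, oligo-esters of 1 or the 2,6-dihydroxy isomer may lower the yield. The fallback sets out from 2 and comes back at 3. Houben–Hoesch reaction of 2 with commercial 3-(4-hydroxyphenyl)propanenitrile (ZnCl2, HCl gas, Et2O, 0 °C) precipitates 1-(2,4-dihydroxyphenyl)-3-(4-hydroxyphenyl)propan-1-iminium chloride F6, which is hydrolysed in hot water to 3.

**Further compounds**
F1 | step 3 | 1-{2-[(tert-butyldimethylsilyl)oxy]-4-[(2E)-3,7-dimethylocta-2,6-dien-1-yl]oxyphenyl}-3-{4-[(tert-butyldimethylsilyl)oxy]phenyl}propan-1-one | CC(C)=CCC/C(C)=C/COc1ccc(C(=O)CCc2ccc(O[Si](C)(C)C(C)(C)C)cc2)c(O[Si](C)(C)C(C)(C)C)c1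
F2 | step 3 | sodium (Z)-enolate of F1 | CC(C)=CCC/C(C)=C/COc1ccc(/C([O-])=C/Cc2ccc(O[Si](C)(C)C(C)(C)C)cc2)c(O[Si](C)(C)C(C)(C)C)c1.[Na+]
F3 | step 3 | (2R)-1-{2-[(tert-butyldimethylsilyl)oxy]-4-[(2E)-3,7-dimethylocta-2,6-dien-1-yl]oxyphenyl}-3-{4-[(tert-butyldimethylsilyl)oxy]phenyl}-2-hydroxypropan-1-one | CC(C)=CCC/C(C)=C/COc1ccc(C(=O)[C@H](O)Cc2ccc(O[Si](C)(C)C(C)(C)C)cc2)c(O[Si](C)(C)C(C)(C)C)c1
F4 | step 2 | 1-{4-[(2E)-3,7-dimethylocta-2,6-dien-1-yl]oxy-2-hydroxyphenyl}ethan-1-one | CC(C)=CCC/C(C)=C/COc1ccc(C(C)=O)c(O)c1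
F5 | step 2 | (2E)-1-{4-[(2E)-3,7-dimethylocta-2,6-dien-1-yl]oxy-2-hydroxyphenyl}-3-(4-hydroxyphenyl)prop-2-en-1-one | CC(C)=CCC/C(C)=C/COc1ccc(C(=O)/C=C/c2ccc(O)cc2)c(O)c1
F6 | step 1 | 1-(2,4-dihydroxyphenyl)-3-(4-hydroxyphenyl)propan-1-iminium chloride | [NH2+]=C(CCc1ccc(O)cc1)c1ccc(O)cc1O.[Cl-]
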